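**Retrosynthetic overview**
- The 3,4,5-trimethoxyphenyl ring is joined last, by C-arylation of an anomeric bromide made from an all-cis 5-aryl-3,4-dimethyl lactone; the aryl enters trans to the three cis groups.
- The all-cis lactone comes from hydrogenation of an (R)-5-aryl-3,4-dimethylbutenolide on the face away from the aryl group.
- Both methyl groups come from Raney Ni desulfurization of a dihydrothiophene-fused butenolide (CH2–S–CH2 becomes two CH3).
- That bicycle is made in one flask from an (R)-γ-hydroxy ynoate and the parent thiocarbonyl ylide: the dihydrothiophene ring forms first, the butenolide ring second; the butenolide ring ends up as the tetrahydrofuran.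
- The ynoate comes from asymmetric alkynylation of 3,4-dimethoxybenzaldehyde with methyl propiolate, the only external source of chirality.

Assumption: the ProPhenol antipode written in step 1 is taken to be the one that gives the (R)-carbinol; if a Mosher ester check shows the opposite sense, the mirror-image ligand is used.

**Step 1**
Reactants: 1 3,4-dimethoxybenzaldehyde; 2 methyl propiolate
Product: 4 methyl (4R)-4-(3,4-dimethoxyphenyl)-4-hydroxybut-2-ynoate, via methylzinc acetylide 3 (not isolated)
Conditions: (S,S)-ProPhenol (20 mol%), Me2Zn (3 equiv), Ph3P=O (40 mol%), toluene, 4 °C; aq. NH4Cl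
Reagents that add atoms: none
Why: Dinuclear zinc–ProPhenol asymmetric alkynylation of an aldehyde, in which the chiral dizinc pocket delivers acetylide 3 to one face of 1 and so sets the carbinol centre (R), the carbon that becomes C2 of the target.

**Step 2**
Reactants: 5 bis(trimethylsilylmethyl) sulfide
Product: 6 bis(trimethylsilylmethyl) sulfoxide
Conditions: NaIO4 (1.05 equiv), MeOH/H2O, 0→25 °C
Reagents that add atoms: sodium periodate, [Na+].[O-]I(=O)(=O)=O
Why: Sulfide-to-sulfoxide oxidation with one equivalent of periodate stops at the sulfoxide, and no stereocentre is formed.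

**Step 3**
Reactants: 4 methyl (4R)-4-(3,4-dimethoxyphenyl)-4-hydroxybut-2-ynoate; 6 bis(trimethylsilylmethyl) sulfoxide
Product: 12 (3R)-3-(3,4-dimethoxyphenyl)-4,6-dihydro-1H,3H-thieno[3,4-c]furan-1-one, via silyl ether 7 (not isolated), via siloxymethyl sulfide 8 (not isolated), via thiocarbonyl ylide 9 (not isolated), via silylated cycloadduct 10 (not isolated), via hydroxy ester 11 (not isolated)
Conditions: BSA (1.2 equiv), DMPU, 25 °C; 6 (3 equiv), 100 °C; then PPTS (cat.), MeOH, 25 °C; toluene, 60 °C
Reagents that add atoms: none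
Why: Sila-Pummerer rearrangement of 6 and loss of (Me3Si)2O give ylide 9 under neutral conditions, its 1,3-dipolar cycloaddition to the electron-poor alkyne of 7 builds the dihydrothiophene, and mild acid methanolysis then frees the hydroxyl, which lactonizes onto the cis ester, so both rings are made in one flask while the silyl-masked carbinol centre is untouched and no new stereocentre arises.

**Step 4**
Reactants: 12 (3R)-3-(3,4-dimethoxyphenyl)-4,6-dihydro-1H,3H-thieno[3,4-c]furan-1-one
Product: 13 (5R)-5-(3,4-dimethoxyphenyl)-3,4-dimethylfuran-2(5H)-one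
Conditions: Raney Ni (W-2, washed to neutral), EtOH, 0→25 °C
Reagents that add atoms: none
Why: Raney Ni reductive desulfurization cleaves the two allylic C–S bonds and turns the CH2–S–CH2 bridge into the two methyl groups, without touching the benzylic centre and without creating a stereocentre.

**Step 5**
Reactants: 13 (5R)-5-(3,4-dimethoxyphenyl)-3,4-dimethylfuran-2(5H)-one
Product: 14 (3S,4R,5S)-5-(3,4-dimethoxyphenyl)-3,4-dimethyldihydrofuran-2(3H)-one
Conditions: H2 (5 bar), 5% Rh/Al2O3, EtOAc, 25 °C
Reagents that add atoms: none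
Why: Heterogeneous syn-hydrogenation of the tetrasubstituted butenolide alkene from the face opposite the C5 aryl group puts both new hydrogens trans to the aryl, which sets C3 and C4 so that the aryl and both methyls are all cis.

**Step 6**
Reactants: 14 (3S,4R,5S)-5-(3,4-dimethoxyphenyl)-3,4-dimethyldihydrofuran-2(3H)-one
Product: 16 (3S,4R,5S)-5-(3,4-dimethoxyphenyl)-3,4-dimethyltetrahydrofuran-2-yl acetate, via aluminium lactolate 15 (not isolated)
Conditions: i-Bu2AlH (1.1 equiv), CH2Cl2, −78 °C; then pyridine, DMAP, Ac2O, −78→0 °C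
Reagents that add atoms: acetic anhydride, CC(=O)OC(C)=O
Why: Reductive acetylation (partial lactone reduction, then acetylation of lactolate 15 in the same flask) gives the anomeric acetate without ring opening, so the three set centres are kept and the acetal carbon is an inconsequential epimer mixture.

**Step 7**
Reactants: 16 (3S,4R,5S)-5-(3,4-dimethoxyphenyl)-3,4-dimethyltetrahydrofuran-2-yl acetate; 17 5-bromo-1,2,3-trimethoxybenzene
Product: 20 Ligraminol A, (2S,3R,4S,5S)-2-(3,4-dimethoxyphenyl)-3,4-dimethyl-5-(3,4,5-trimethoxyphenyl)tetrahydrofuran, via aryl Grignard reagent 18 (not isolated), via anomeric bromide 19 (not isolated)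
Conditions: 17, Mg, THF, 40 °C; 16, Me3SiBr, CH2Cl2, −78 °C; then 18 (2 equiv), Li2CuCl4 (5 mol%), THF, −78→−40 °C
Reagents that add atoms: none
Why: Copper-catalysed C-arylation of the anomeric bromide by the aryl Grignard reagent proceeds through the cyclic oxocarbenium ion (as in trans-2,5-diaryltetrahydrofuran syntheses), and the aryl adds to the face opposite the three cis substituents, which sets C5 (S) trans to the neighbouring methyl.

**Compound list**
1 | 3,4-dimethoxybenzaldehyde | COc1ccc(C=O)cc1OC | starting material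
2 | methyl propiolate | C#CC(=O)OC | starting material
3 | methyl 3-(methylzincio)prop-2-ynoate (methylzinc acetylide) | C[Zn]C#CC(=O)OC | intermediate
4 | methyl (4R)-4-(3,4-dimethoxyphenyl)-4-hydroxybut-2-ynoate | COc1ccc([C@@H](O)C#CC(=O)OC)cc1OC | intermediate
5 | bis(trimethylsilylmethyl) sulfide | C[Si](C)(C)CSC[Si](C)(C)C | starting material
6 | bis(trimethylsilylmethyl) sulfoxide | C[Si](C)(C)CS(=O)C[Si](C)(C)C | intermediate
7 | methyl (4R)-4-(3,4-dimethoxyphenyl)-4-(trimethylsilyloxy)but-2-ynoate | COc1ccc([C@@H](O[Si](C)(C)C)C#CC(=O)OC)cc1OC | intermediate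
8 | trimethylsilylmethyl (trimethylsilyloxy)methyl sulfide | C[Si](C)(C)CSCO[Si](C)(C)C | intermediate
9 | thioformaldehyde S-methylide (parent thiocarbonyl ylide) | [CH2-][S+]=C | intermediate
10 | methyl 4-[(R)-(3,4-dimethoxyphenyl)(trimethylsilyloxy)methyl]-2,5-dihydrothiophene-3-carboxylate | COc1ccc([C@@H](O[Si](C)(C)C)C2=C(C(=O)OC)CSC2)cc1OC | intermediate
11 | methyl 4-[(R)-(3,4-dimethoxyphenyl)(hydroxy)methyl]-2,5-dihydrothiophene-3-carboxylate | COc1ccc([C@@H](O)C2=C(C(=O)OC)CSC2)cc1OC | intermediate
12 | (3R)-3-(3,4-dimethoxyphenyl)-4,6-dihydro-1H,3H-thieno[3,4-c]furan-1-one | COc1ccc([C@H]2OC(=O)C3=C2CSC3)cc1OC | intermediate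
13 | (5R)-5-(3,4-dimethoxyphenyl)-3,4-dimethylfuran-2(5H)-one | COc1ccc([C@H]2OC(=O)C(C)=C2C)cc1OC | intermediate
14 | (3S,4R,5S)-5-(3,4-dimethoxyphenyl)-3,4-dimethyldihydrofuran-2(3H)-one (aryl and both methyls cis) | COc1ccc([C@H]2OC(=O)[C@@H](C)[C@H]2C)cc1OC | intermediate
15 | diisobutylaluminium (3S,4R,5S)-5-(3,4-dimethoxyphenyl)-3,4-dimethyltetrahydrofuran-2-olate (both C2 epimers) | COc1ccc([C@H]2OC(O[Al](CC(C)C)CC(C)C)[C@@H](C)[C@H]2C)cc1OC | intermediate
16 | (3S,4R,5S)-5-(3,4-dimethoxyphenyl)-3,4-dimethyltetrahydrofuran-2-yl acetate (both C2 epimers) | COc1ccc([C@H]2OC(OC(C)=O)[C@@H](C)[C@H]2C)cc1OC | intermediate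
17 | 5-bromo-1,2,3-trimethoxybenzene | COc1cc(Br)cc(OC)c1OC | starting material
18 | (3,4,5-trimethoxyphenyl)magnesium bromide | COc1cc([Mg]Br)cc(OC)c1OC | intermediate
19 | (3S,4R,5S)-2-bromo-5-(3,4-dimethoxyphenyl)-3,4-dimethyltetrahydrofuran (both C2 epimers) | COc1ccc([C@H]2OC(Br)[C@@H](C)[C@H]2C)cc1OC | intermediate
20 | Ligraminol A, (2S,3R,4S,5S)-2-(3,4-dimethoxyphenyl)-3,4-dimethyl-5-(3,4,5-trimethoxyphenyl)tetrahydrofuran | COc1ccc([C@H]2O[C@H](c3cc(OC)c(OC)c(OC)c3)[C@@H](C)[C@H]2C)cc1OC | target

**Step count and risks**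
Total steps: 7 (step 2 is a one-step reagent preparation). Longest linear sequence: 6 steps (1, 3, 4, 5, 6, 7) from 3,4-dimethoxybenzaldehyde.

The three steps most likely to fail:

Step 3. The short-lived ylide may add only slowly to a mono-activated, hindered alkyne. The fallback sets out from 4: MnO2 (CH2Cl2, 25 °C) gives the far more electrophilic ynone methyl 4-(3,4-dimethoxyphenyl)-4-oxobut-2-ynoate F1. The ylide from 6 (DMPU, 100 °C) adds to it to give methyl 4-(3,4-dimethoxybenzoyl)-2,5-dihydrothiophene-3-carboxylate F2. Oxazaborolidine-catalysed borane reduction (B-methyl CBS catalyst, antipode chosen for the R carbinol, BH3·SMe2, THF, −20 °C) then sets the stereocentre after the sulfur ring is built and gives 11, which lactonizes to 12, where the route is rejoined.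

Step 4. Raney Ni may hydrogenolyse the benzylic, allylic lactone C–O bond or erode the ee. The fallback sets out from 4 and installs both methyl groups without sulfur: Me2CuLi (3 equiv, THF, −78 °C; syn carbocupration) and then MeI/DMPU trapping of the α-cuprio enoate give methyl (2Z,4R)-4-(3,4-dimethoxyphenyl)-4-hydroxy-2,3-dimethylbut-2-enoate F3, which lactonizes on PPTS work-up to 13, where the route is rejoined.

Step 7. The anomeric bromide may lose HBr to the enol ether, or trans selectivity may erode. The fallback sets out from 16: BF3·OEt2-promoted Friedel–Crafts reaction with 2,6-dimethoxyphenol (CH2Cl2, −78→−20 °C; attack para to OH and anti to the three cis groups) gives 4-[(2S,3S,4R,5S)-5-(3,4-dimethoxyphenyl)-3,4-dimethyloxolan-2-yl]-2,6-dimethoxyphenol F4. Its free para-hydroxyl also allows equilibration to the trans isomer through the quinone methide if needed. MeI, K2CO3 in acetone then gives 20.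

**Further compounds**
F1 | step 3 | methyl 4-(3,4-dimethoxyphenyl)-4-oxobut-2-ynoate | COC(=O)C#CC(=O)c1ccc(OC)c(OC)c1
F2 | step 3 | methyl 4-(3,4-dimethoxybenzoyl)-2,5-dihydrothiophene-3-carboxylate | COC(=O)C1=C(C(=O)c2ccc(OC)c(OC)c2)CSC1
F3 | step 4 | methyl (2Z,4R)-4-(3,4-dimethoxyphenyl)-4-hydroxy-2,3-dimethylbut-2-enoate | COC(=O)/C(C)=C(/C)[C@H](O)c1ccc(OC)c(OC)c1
F4 | step 7 | 4-[(2S,3S,4R,5S)-5-(3,4-dimethoxyphenyl)-3,4-dimethyloxolan-2-yl]-2,6-dimethoxyphenol | COc1ccc([C@H]2O[C@H](c3cc(OC)c(O)c(OC)c3)[C@@H](C)[C@H]2C)cc1OC
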